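No run can show what more gas does: east and south held the same saturation, 1.7 mM, as the flask does.

in all of them: gas phase 1.7 mM (held)

| flask | substrate | remark | time |
|---|---|---|---|
| east | 28 mM | run made earlier |  |
| south | 44 mM | run made earlier |  |
| flask | 20 mM |  | 8.0 min |

| run | time / min | target / % | substrate / % |
|---|---|---|---|
| east | 1.33 | 22.2 | 15.8 |
| east | 2.50 | 20.9 | 5.6 |
| east | 4.00 | 15.7 | 3.2 |
| east | 5.00 | 14.4 | 2.4 |
| east | 6.00 | 11.8 | 0 |
| east | 8.00 | 8.6 | 2.5 |
| south | 0.500 | 13.4 | 32.2 |
| south | 1.50 | 17.9 | 10.3 |
| south | 3.00 | 15.3 | 2.3 |
| south | 4.00 | 12.0 | 0.9 |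
| south | 6.00 | 7.0 | 0 |
| south | 8.00 | 5.7 | 0 |

(readings scatter by 1 percentage point)

- the analysis behind the earlier runs scatters by 1 percentage point, standard deviation
- at the start none of the gas phase is in solution

1. how much target there is at 8.0 min, in percent of the substrate charged
2. the change that raises the amount of target at 8.0 min, in percent of the substrate charged most ("none" if none brings more than 2 percentage points) (Sunday's / Tuesday's / none)
3. amount of target at 8.0 min, in percent of the substrate charged, after Tuesday's

- Sunday's: doubling the saturation concentration of gas phase, all else as stated
- Tuesday's: doubling the transfer coefficient of the gas phase, all else as stated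

Two chemists argue. The maker says target is made from gas, so doubling the saturation feeds it. The fader says that what stands at 8.0 min is a remnant: east falls from 20.9% at 2.50 min to 8.6% at 8.00 min, and south from 15.3% at 3.00 min to 5.7% at 8.00 min.

Her quantity is the fading constant k_f, the first-order rate at which target falls late in a run, taken as the mean of those two logarithmic falls per minute: 0.179 min⁻¹. If gas takes part, it is a pseudo-first-order constant.

I side with her. The top readings, 22.2% in east and 17.9% in south, rise as the charge falls, and carried on in the logarithm of the charge they give the flask about 25.4%. Fading from 2.50 min keeps a factor 0.373, so I reckon 9.47%. If gas feeds the fade, Sunday's costs that factor again, and the top would have to reach 68.1% to break even. I expect no gain there. Tuesday's speeds the filling of the solution, but south already shows 13.4% target at 0.500 min, so I keep my figure and answer none.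

The forecast, higher than my figure, says 11%, 11.8% after Tuesday's, and Sunday's: “Doubling saturation should favour target over the second-order loss”.

The flask gives 9.04%, and 9.05% after Tuesday's; the best change is none, since Sunday's moves target by −4.6 percentage points and Tuesday's by 0.012 points.

    target ⇌ isomer of the product (K = 2.00, k = 0.00290 s⁻¹)
    2 substrate → homo dimer (k = 0.640 M⁻¹ s⁻¹)
    gas phase ⇌ dissolved gas, rate k3*(csat - [dissolved gas]) (kL = 6.80 s⁻¹)
    substrate + dissolved gas → target (k = 5.70 M⁻¹ s⁻¹)
    dissolved gas + target → over-reacted product (k = 1.60 M⁻¹ s⁻¹)

In the flask, 0.179 min⁻¹ carries 19.1% at 4.00 min to 9.33% at 8.0 min, against the 9.04% found. The maker's view holds for the making step by itself: with its rate constant doubled, target at 8.0 min is 10.4%, above 9.04%. Run backward from 9.04%, the same constant gives 15.5% for the neighbour flask read at 5.0 min, and that neighbour holds 15.7%.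

The runs are calculated on assumed constants; scatter was added.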